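## The problem

Numbering used throughout: decalin carbons C1–C10, C11 the methylene carbon on C4, C12, C13 and C14 the methyl groups on C5, C8 and C9, C15 the benzylic carbon, C1′–C6′ the arene (C1′ on C15, CH2OH on C3′, OH on C5′, sulfate on C6′); β is the face of C12.

The target 29 is a rearranged drimane. Rings A and B are trans-fused (C12 β, H10 α), and ring B carries the quaternary C9 (C14 β and axial, C15 α and equatorial) and C8 (C13 β, equatorial). Four contiguous stereocentres must be set, two of them quaternary with 1,3-diaxial methyl groups. C5 and C10 are vicinal and can be made in one event; once fixed, allylic strain at C10 and the chair of ring B can pass their information to C9 and then to C8. The C4=C11 methylene is a 1,1-disubstituted alkene beside a quaternary carbon. It migrates into the ring under acid and does not survive hydrogenation, so it must come late. The arene carries three different oxygens: the sulfate monoester sits on the more hindered O6′, the two phenolic oxygens must be told apart, and the benzylic alcohol para to O6′ ionises easily once that phenol is free. The sulfate tolerates neither acid nor the conditions of most C–C bond formations and therefore goes on last. The opening is ring A. C1–C5 and C10 form a six-membered ring in which C4 is derivable from oxygen, C5 is a methyl-bearing quaternary carbon attached to C6, and C10 carries C9 trans to C6. That is the pattern of a cycloadduct between a 1-oxygenated butadiene (C4 to C1) and an (E)-2-methyl-2-enal whose formyl carbon is C6 and whose β-substituent is C9.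

## Retrosynthesis

**Sulfate and arene unmasking (29 ⇐ 27 ⇐ 26 ⇐ 24).** The S–O6′ bond and the two O–Si bonds are cut first. The sulfate is put on phenol 26, the only free hydroxyl at that stage, and the two triisopropylsilyl ethers of 27 fall to fluoride, which the sulfate and the alkene both tolerate. Phenol 26 comes from the methoxymethyl ether 24. The forward reaction must cleave an aryl acetal without acid strong enough to move the alkene or strip the silyl ethers.

**Ring A methylene (24 ⇐ 23 ⇐ 22 ⇐ 21).** The C4=C11 bond is cut to ketone 23 and a one-carbon phosphorus ylide. The alternative, ending a cationic sequence by proton loss, cannot guarantee the exocyclic position; a ketone can. Ketone 23 comes from alcohol 22 and its triethylsilyl ether 21. This oxygen is the one the cycloaddition places at C4, so it costs no extra step. The triethylsilyl group must be the most labile silyl group in the molecule.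

**Ring B (21 ⇐ 20 ⇐ 19).** The C8–C9 bond is cut. Alkenyl triflate 19 closes onto the styrene carbon C9 in a reductive Heck cyclisation to give 20, and hydrogenation of the C8 methylene gives 21. The neighbouring option, a C8 alkyl radical from a 3-iodobutyl chain, must attack a fully substituted alkene carbon while a doubly activated hydrogen (H10) lies in 1,5-relation; it is kept only as a fallback. The precursor 19 is monocyclic and has two stereocentres fewer. The closure is asked to form the quaternary C9 with C14 axial, and the hydrogenation to deliver hydrogen to the α face.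

**Side chain (19 ⇐ 17 ⇐ 16 ⇐ 13).** The C6–C7 bond is cut. The formyl group of 13 is extended with ketophosphonate 14 to enone 16, and both disubstituted alkenes are then hydrogenated to 17. The ring A alkene must go before ring closure because C3 is also six atoms from C8 and would compete with C9. The trisubstituted styrene has to survive this hydrogenation.

**Ring A, the key cut (13 ⇐ 10 + 12).** C4–C5 and C1–C10 are cut in a Diels–Alder sense to dienal 10 and siloxydiene 12. This single step makes the quaternary C5, sets C10 and delivers the C4 oxygen. No other cut of ring A gives both ring-fusion centres at once from achiral, planar components. The forward reaction needs face selection by a chiral acid catalyst and reaction at the α,β- rather than the γ,δ-alkene of 10.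

**Dienal and diene (10 ⇐ 9 ⇐ 7; 12 ⇐ 11).** The two (E)-trisubstituted alkenes of 10 are cut by successive Wittig disconnections with the same formyl ylide 8, via enal 9, back to aldehyde 7. This avoids hydroxide-mediated aldol chemistry, which the aryl silyl ether would not survive. Diene 12 comes from crotonaldehyde 11 in one step.

**Arene (7 ⇐ 5 ⇐ 4 ⇐ 3 ⇐ 2 ⇐ 1).** The formyl group of 7 (the future C15) is traced to the bromine of 5, the two silyl ethers to diol 4, and the alcohol to aldehyde 3. The acetal on O6′ is traced to catechol 2, where the oxygen para to the formyl group is the more acidic, and 2 to 5-bromovanillin 1. All four arene substituents are already in place in 1.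

## Roads not taken

**Alternative 1:** No ring bond is cut. The C5–C12 and C9–C14 bonds and the C4=C11 alkene are traced to a normal drimane, the 8(12)-ene A2, which has the arylmethyl group on C9, a methyl on C10 and a gem-dimethyl C4, and is reachable from a chiral-pool drimane lactone. Forward, BF3·OEt2 or a stronger confined Brønsted acid protonates the exocyclic alkene of A2. Four suprafacial 1,2-shifts follow (H9 to C8, the C10 methyl to C9, H5 to C10, a C4 methyl to C5), and proton loss from the remaining C4 methyl gives A1.
- Merits: all four stereocentres are relayed from a cheap enantiopure terpenoid, no ring is built, and the path to the skeleton is much shorter. On step count this road is better than the chosen one.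
- Weak points: the final C4 cation can lose H3 to give the more substituted ring alkene instead of the methylene. The cascade can stop at the C9 or C10 cation, and the electron-rich arene can trap any of the cations.
- A1 is also far from 29 on the arene side. It needs a bromide turned into CH2OH and two methyl ethers cleaved by Lewis acids that the 4(11)-alkene does not tolerate, and the two oxygens are not differentiated.
- Against its brevity the chosen plan sets an alkene position fixed by a ketone, a defined control element for every stereocentre, and an arene that arrives with the protecting groups the sulfate endgame needs.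

**Alternative 2:** Both rings are cut at once, at C9–C10 and C4–C5, to an acyclic α-arylmethyl β-keto ester with an (E)-alkene and a terminal alkyne, carried as an 8-phenylmenthyl ester, where the auxiliary enantiomer is chosen to lead to the 5S series. Forward, Mn(OAc)3·2H2O (trivalent manganese) oxidises the keto ester to the C9 radical. This closes ring B 6-endo at C10 and then ring A 6-exo-dig from C5, giving A3.
- Merits: one step forms both rings, both quaternary carbons and the C4 methylene. In ring construction it is more convergent than the chosen plan, which needs steps 9 and 13 for the same bonds.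
- Weak points: absolute control rests on an ester auxiliary remote from the forming bonds, and the oxidant meets an electron-rich arene.
- A3 is at the wrong oxidation level at two carbons. The C9 ester must become a methyl group (a neopentyl deoxygenation). The C8 ketone must become a secondary methyl by methylenation and hydrogenation, in the presence of the C4 methylene and an allyl ether that hydrogenation cannot distinguish from the new alkene.
- The chosen plan pays one more ring-forming step but reaches C8, C9 and C14 at their final oxidation level directly and hydrogenates before C11 exists.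

**Alternative 3:** The arene is cut instead of the decalin. C2′–C3′ and C1′=C6′ are disconnected to the methyl ketone A5 and the enone ester A6. Forward, the LiN(i-Pr)2-derived methyl enolate of A5 adds to A6, and the α-alkoxy ketone then condenses onto the C1′ carbonyl to give the 2-allyloxycyclohexenone A4, which is aromatised later.
- Merits: the two arene oxygens are different from the start (O6′ as an allyl enol ether, O5′ as a ketone), so the sulfate position is unambiguous. Here it is better than the chosen plan, which must earn the distinction by a regioselective mono-protection (step 2) and a chemoselective acetal cleavage (step 18).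
- Weak points: A5 already contains the whole stereochemical problem and the sensitive methylene, so the hard part is only moved. A6 has two electrophilic alkene carbons. Aromatising A4 means dehydrogenation and ester reduction beside an exocyclic alkene and an allyl ether.
- Against its cleaner oxygen differentiation the chosen plan sets a preformed, inexpensive arene and a catalytic enantioselective entry to the decalin.

Key step: step 9

Abbreviation in names: Ar = 2-(methoxymethoxy)-3-(triisopropylsilyloxy)-5-[(triisopropylsilyloxy)methyl]phenyl.

Assumption: the target is taken as the free aryl hydrogen sulfate as drawn; it is released from its tetrabutylammonium salt 28 only in the last operation and should be kept cold and dilute.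

## Route

Step 1
Reactants: 1 5-bromovanillin (3-bromo-4-hydroxy-5-methoxybenzaldehyde)
Product: 2 3-bromo-4,5-dihydroxybenzaldehyde
Conditions: AlCl3, pyridine, CH2Cl2, reflux; then aq. HCl
Reagents that add atoms: none
Why: O-demethylation of an o-hydroxyanisole: aluminium chelates the two adjacent oxygens and pyridine removes the activated methyl group; the aldehyde and the bromide are inert.

Step 2
Reactants: 2 3-bromo-4,5-dihydroxybenzaldehyde
Product: 3 3-bromo-5-hydroxy-4-(methoxymethoxy)benzaldehyde
Conditions: MOMCl (1.05 equiv), i-Pr2NEt, THF, 0 °C
Reagents that add atoms: chloromethyl methyl ether, COCCl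
Why: Regioselective O-alkylation: the hydroxyl para to the formyl group and ortho to bromine is the more acidic, so the amine forms its phenoxide preferentially and one equivalent of electrophile gives the 4-O-acetal (the future O6′).

Step 3
Reactants: 3 3-bromo-5-hydroxy-4-(methoxymethoxy)benzaldehyde
Product: 4 3-bromo-5-(hydroxymethyl)-2-(methoxymethoxy)phenol
Conditions: NaBH4, MeOH/THF, 0 °C
Reagents that add atoms: none
Why: Borohydride reduction of an aryl aldehyde; the acetal and the aryl bromide are untouched.

Step 4
Reactants: 4 3-bromo-5-(hydroxymethyl)-2-(methoxymethoxy)phenol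
Product: 5 {[3-bromo-4-(methoxymethoxy)-5-(triisopropylsilyloxy)phenyl]methoxy}triisopropylsilane (ArBr)
Conditions: i-Pr3SiCl (2.5 equiv), imidazole, DMF, rt
Reagents that add atoms: chlorotriisopropylsilane, CC(C)[Si](Cl)(C(C)C)C(C)C
Why: Imidazole-promoted silylation of the phenol and the primary alcohol with one reagent; the same bulky silyl group on both oxygens allows a single fluoride deprotection at the end and outlasts the triethylsilyl ether introduced later.

Step 5
Reactants: 5 aryl bromide ArBr
Product: 7 2-(methoxymethoxy)-3-(triisopropylsilyloxy)-5-[(triisopropylsilyloxy)methyl]benzaldehyde (ArCHO), via aryllithium 6 (not isolated)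
Conditions: n-BuLi, THF, −78 °C; DMF; aq. NH4Cl
Reagents that add atoms: N,N-dimethylformamide, CN(C)C=O
Why: Bromine–lithium exchange gives an aryllithium stabilised by the ortho acetal oxygen, and formylation with the amide installs C15; the silyloxy group is meta to lithium, so no silyl shift to carbon is possible.

Step 6
Reactants: 7 ArCHO; 8 2-(triphenylphosphoranylidene)propanal
Product: 9 (E)-3-Ar-2-methylprop-2-enal
Conditions: 8 (1.1 equiv), toluene, 90 °C
Reagents that add atoms: none
Why: Wittig reaction of a stabilised formyl ylide, (E)-selective by reversible betaine formation; no base is present, so the aryl silyl ether is safe.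

Step 7
Reactants: 9 (E)-3-Ar-2-methylprop-2-enal; 8 2-(triphenylphosphoranylidene)propanal
Product: 10 (2E,4E)-5-Ar-2,4-dimethylpenta-2,4-dienal
Conditions: 8 (1.5 equiv), toluene, 110 °C
Reagents that add atoms: none
Why: Second Wittig homologation with the same stabilised ylide gives the (2E,4E)-dienal; the less electrophilic enal needs the higher temperature, which also keeps step 6 from over-running.

Step 8
Reactants: 11 (E)-crotonaldehyde
Product: 12 (E)-1-(triethylsilyloxy)buta-1,3-diene
Conditions: Et3SiOTf, Et3N, Et2O, 0 °C → rt; distillation
Reagents that add atoms: triethylsilyl trifluoromethanesulfonate, CC[Si](CC)(CC)OS(=O)(=O)C(F)(F)F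
Why: Soft enolisation: O-silylation of the aldehyde and γ-deprotonation by the amine give the dienol silyl ether, mainly as the (E)-isomer; the minor (Z)-isomer cannot easily reach the s-cis conformer and is inert in step 9.

Step 9
Reactants: 10 (2E,4E)-5-Ar-2,4-dimethylpenta-2,4-dienal; 12 (E)-1-(triethylsilyloxy)buta-1,3-diene
Product: 13 (1S,2R,6S)-6-[(E)-1-Ar-prop-1-en-2-yl]-1-methyl-2-(triethylsilyloxy)cyclohex-3-ene-1-carbaldehyde (ring A with 4α-OSiEt3; 5β-CH3; 5α-CHO; 10α-H)
Conditions: (S)-3,3-diphenyl-1-(o-tolyl)tetrahydro-1H,3H-pyrrolo[1,2-c][1,3,2]oxazaborole (20 mol%), HNTf2 (18 mol%), 12 (3 equiv), CH2Cl2, −78 → −40 °C; Et3N quench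
Reagents that add atoms: none
Why: The N-protonated oxazaborolidine binds the formyl oxygen of 10 through boron (s-trans enal, formyl C–H held by the ring oxygen) and lowers the LUMO of the C5=C10 bond, which then undergoes a concerted, asynchronous [4+2] cycloaddition with 12. The closest known reaction type is the cationic oxazaborolidine-catalysed Diels–Alder reaction of 2-methyl-2-enals with 1-oxygenated butadienes to give formyl-bearing quaternary centres. Ring A closes in a six-membered suprafacial–suprafacial pericyclic mode, forming C4–C5 and C1–C10. Regiochemistry follows from the diene polarisation: the unsubstituted terminus C1 has the larger HOMO coefficient and bonds to the β-carbon C10, so the siloxy carbon C4 bonds to C5. The C5/C10 relationship is set by the (E)-geometry of the enal: suprafacial addition puts C6 and C9 trans and C12 cis to C9, which is the trans ring fusion. The absolute configuration is set by the catalyst: its phenyl group stacks under the Cα-Si face of the bound enal, so the diene adds to the Cα-Re face and gives (5S,10S); the mirror-image catalyst is equally available should the sense need reversing. C4 is set by the formyl-endo approach of the (E)-diene (OSiEt3 cis to CHO), but this centre is later made trigonal, so its epimer would serve as well. The step needs reaction at the α,β- rather than the γ,δ-alkene, which is secured because only the alkene adjacent to the coordinated carbonyl is strongly activated and the distal one is trisubstituted and aryl-conjugated.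

Step 10
Reactants: 13 cycloadduct aldehyde; 14 dimethyl (2-oxopropyl)phosphonate
Product: 16 (E)-4-[ring A of 13]but-3-en-2-one (C6=C7 and C8=O new; 4α-OSiEt3; 5β-CH3; 10β-[(E)-1-Ar-prop-1-en-2-yl] unchanged), via sodium phosphonate 15 (not isolated)
Conditions: 14, NaH, THF, 0 °C; then 13, 0 → 45 °C
Reagents that add atoms: none
Why: Horner–Wadsworth–Emmons olefination; the phosphonate anion is nucleophilic enough for the neopentyl aldehyde and gives the (E)-enone, and the aldehyde has no α-hydrogen, so nothing can epimerise or eliminate.

Step 11
Reactants: 16 (E)-enone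
Product: 17 4-[ring A cyclohexyl]butan-2-one (C6–C7 and C2–C3 saturated; styrene C9=C15 intact; 4α-OSiEt3; 5β-CH3; 10α-H)
Conditions: H2 (3 atm), RhCl(PPh3)3 (10 mol%), benzene, rt
Reagents that add atoms: none
Why: Homogeneous hydrogenation with this rhodium complex reduces 1,2-disubstituted alkenes (here the enone alkene and the ring A alkene) far faster than trisubstituted ones, so the styrene needed for ring closure and the ketone remain.

Step 12
Reactants: 17 saturated methyl ketone
Product: 19 alkenyl triflate 4-[ring A cyclohexyl]but-1-en-2-yl trifluoromethanesulfonate (C8(OTf)=C13H2), via lithium enolate 18 (not isolated)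
Conditions: LiN(i-Pr)2, THF, −78 °C; PhNTf2, −78 → 0 °C
Reagents that add atoms: N-phenylbis(trifluoromethanesulfonimide), O=S(=O)(N(c1ccccc1)S(=O)(=O)C(F)(F)F)C(F)(F)F
Why: Kinetic deprotonation of a methyl ketone by a hindered amide at low temperature occurs at the methyl group, and O-sulfonylation of the terminal enolate gives the 1-alken-2-yl triflate.

Step 13
Reactants: 19 alkenyl triflate
Product: 20 trans-decalin with 8(13)-methylene; 9β-CH3; 9α-CH2Ar; 5β-CH3; 10α-H; 4α-OSiEt3
Conditions: Pd(OAc)2 (10 mol%), PPh3 (25 mol%), HCO2Na (2 equiv), n-Bu4NCl, DMF, 70 °C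
Reagents that add atoms: none
Why: Intramolecular reductive Heck cyclisation: zerovalent palladium inserts into the C8–OTf bond, the alkenylpalladium adds 6-exo-trig across C9=C15 to form the quaternary C9, and the resulting benzylpalladium, which has no β-hydrogen, is reduced by formate to the CH2Ar group. C9 is set by allylic strain: in the chair-like closure the C10–H bond eclipses C9=C15, which places C14 axial (β, cis to C12) and C15 equatorial; the other rotamer would push the aryl-bearing alkene carbon against C4 and C12.

Step 14
Reactants: 20 8(13)-methylene decalin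
Product: 21 trans-decalin with 8β-CH3; 9β-CH3; 9α-CH2Ar; 5β-CH3; 10α-H; 4α-OSiEt3
Conditions: H2 (1 atm), PtO2, EtOAc, rt
Reagents that add atoms: none
Why: Heterogeneous hydrogenation of the exocyclic alkene from the α face, because the β face of ring B is covered by the axial C12 and C14 methyl groups; hydrogen arrives axially at C8 and leaves C13 equatorial and β, which is also the more stable arrangement. Platinum is chosen over palladium to limit alkene migration and benzylic C–O cleavage.

Step 15
Reactants: 21 triethylsilyl ether
Product: 22 4α-hydroxy decalin (arene protection unchanged)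
Conditions: pyridinium p-toluenesulfonate, MeOH/CH2Cl2, rt
Reagents that add atoms: none
Why: Mild acid methanolysis removes the triethylsilyl ether, which is several orders of magnitude more labile than the triisopropylsilyl ethers; the aryl acetal needs much stronger acid.

Step 16
Reactants: 22 4α-alcohol
Product: 23 decalin-4-one (5β,8β,9β-trimethyl; 9α-CH2Ar; 10α-H)
Conditions: DMP (1,1,1-triacetoxy-1,1-dihydro-1,2-benziodoxol-3(1H)-one), NaHCO3, CH2Cl2, rt
Reagents that add atoms: none
Why: Hypervalent iodine oxidation of a hindered secondary alcohol under buffered, non-acidic conditions; there is no free phenol to be oxidised and C5 is quaternary, so no centre can epimerise.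

Step 17
Reactants: 23 decalin-4-one
Product: 24 4(11)-methylene decalin with fully protected arene
Conditions: Ph3PCH3Br (5 equiv), KOt-Bu (4.5 equiv), toluene, 90 °C
Reagents that add atoms: methyltriphenylphosphonium bromide, C[P+](c1ccccc1)(c1ccccc1)c1ccccc1.[Br-]
Why: Wittig methylenation with the small unstabilised ylide at elevated temperature, the standard answer to a ketone flanked by a quaternary carbon; the phosphonium salt is kept in excess over the base so that no free alkoxide attacks the aryl silyl ether.

Step 18
Reactants: 24 4(11)-methylene decalin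
Product: 26 C6′ phenol 2-(triisopropylsilyloxy)-4-[(triisopropylsilyloxy)methyl]-6-(decalinylmethyl)phenol, via aryl trimethylsilyl ether 25 (not isolated)
Conditions: Me3SiOTf, 2,2′-bipyridyl, CH2Cl2, 0 °C → rt; then H2O
Reagents that add atoms: none
Why: Silyl triflate–bipyridyl cleavage of an aromatic methoxymethyl ether: the pyridine-complexed silyl cation activates the acetal, the bipyridyl takes up the methoxymethyl fragment and the aryl oxygen is silylated, and water then hydrolyses the labile aryl trimethylsilyl ether. The medium is buffered by the base, so the exocyclic alkene and the bulky silyl ethers are expected to remain.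

Step 19
Reactants: 26 C6′ phenol
Product: 27 pyridinium aryl sulfate (O6′–SO3−; O5′ and the benzylic oxygen as triisopropylsilyl ethers)
Conditions: SO3·pyridine (5 equiv), pyridine, 50 °C
Reagents that add atoms: sulfur trioxide–pyridine complex, [O-]S(=O)(=O)[n+]1ccccc1
Why: O-sulfation of the only free hydroxyl group by the amine–SO3 complex; the weakly basic medium does not ionise the phenol enough to allow silyl migration, and the less hindered O5′ is the favoured site for the silyl group in any case.

Step 20
Reactants: 27 pyridinium aryl sulfate
Product: 29 2-hydroxy-4-(hydroxymethyl)-6-{[(5S,8S,9R,10S)-5,8,9-trimethyl-4-methylidenedecalin-9-yl]methyl}phenyl hydrogen sulfate (target), via tetrabutylammonium sulfate 28 (not isolated)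
Conditions: n-Bu4NF, THF, 0 °C → rt; then sulfonic acid cation-exchange resin (H+ form), MeOH/H2O, 0 °C
Reagents that add atoms: none
Why: Fluoride cleaves the aryl and benzylic silyl ethers, while the anionic sulfate monoester is inert to fluoride and base; with O6′ sulfated the benzylic alcohol no longer ionises easily, and cold cation exchange releases the hydrogen sulfate.

## Compound list

1 | 5-bromovanillin | COc1cc(C=O)cc(Br)c1O | starting material
2 | 3-bromo-4,5-dihydroxybenzaldehyde | O=Cc1cc(O)c(O)c(Br)c1 | intermediate
3 | 3-bromo-5-hydroxy-4-(methoxymethoxy)benzaldehyde | COCOc1c(O)cc(C=O)cc1Br | intermediate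
4 | 3-bromo-5-(hydroxymethyl)-2-(methoxymethoxy)phenol | COCOc1c(O)cc(CO)cc1Br | intermediate
5 | {[3-bromo-4-(methoxymethoxy)-5-(triisopropylsilyloxy)phenyl]methoxy}triisopropylsilane (ArBr) | COCOc1c(O[Si](C(C)C)(C(C)C)C(C)C)cc(CO[Si](C(C)C)(C(C)C)C(C)C)cc1Br | intermediate
6 | aryllithium ArLi | COCOc1c(O[Si](C(C)C)(C(C)C)C(C)C)cc(CO[Si](C(C)C)(C(C)C)C(C)C)cc1[Li] | intermediate
7 | 2-(methoxymethoxy)-3-(triisopropylsilyloxy)-5-[(triisopropylsilyloxy)methyl]benzaldehyde (ArCHO) | COCOc1c(O[Si](C(C)C)(C(C)C)C(C)C)cc(CO[Si](C(C)C)(C(C)C)C(C)C)cc1C=O | intermediate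
8 | 2-(triphenylphosphoranylidene)propanal | CC(C=O)=P(c1ccccc1)(c1ccccc1)c1ccccc1 | starting material
9 | (E)-3-Ar-2-methylprop-2-enal | O=C/C(C)=C/c1cc(CO[Si](C(C)C)(C(C)C)C(C)C)cc(O[Si](C(C)C)(C(C)C)C(C)C)c1OCOC | intermediate
10 | (2E,4E)-5-Ar-2,4-dimethylpenta-2,4-dienal | O=C/C(C)=C/C(C)=C/c1cc(CO[Si](C(C)C)(C(C)C)C(C)C)cc(O[Si](C(C)C)(C(C)C)C(C)C)c1OCOC | intermediate
11 | (E)-crotonaldehyde | C/C=C/C=O | starting material
12 | (E)-1-(triethylsilyloxy)buta-1,3-diene | C=C/C=C/O[Si](CC)(CC)CC | intermediate
13 | (1S,2R,6S)-6-[(E)-1-Ar-prop-1-en-2-yl]-1-methyl-2-(triethylsilyloxy)cyclohex-3-ene-1-carbaldehyde | O=C[C@]1(C)[C@H](O[Si](CC)(CC)CC)C=CC[C@H]1/C(C)=C/c2cc(CO[Si](C(C)C)(C(C)C)C(C)C)cc(O[Si](C(C)C)(C(C)C)C(C)C)c2OCOC | intermediate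
14 | dimethyl (2-oxopropyl)phosphonate | COP(=O)(CC(C)=O)OC | starting material
15 | sodium salt of dimethyl (2-oxopropyl)phosphonate | [Na+].COP(=O)([CH-]C(C)=O)OC | intermediate
16 | (E)-enone: 4-[ring A of 13]but-3-en-2-one | CC(=O)/C=C/[C@]1(C)[C@H](O[Si](CC)(CC)CC)C=CC[C@H]1/C(C)=C/c2cc(CO[Si](C(C)C)(C(C)C)C(C)C)cc(O[Si](C(C)C)(C(C)C)C(C)C)c2OCOC | intermediate
17 | saturated methyl ketone (ring A cyclohexane; 4α-OSiEt3, 5β-CH3, 10α-H, styrene intact) | CC(=O)CC[C@]1(C)[C@H](O[Si](CC)(CC)CC)CCC[C@H]1/C(C)=C/c2cc(CO[Si](C(C)C)(C(C)C)C(C)C)cc(O[Si](C(C)C)(C(C)C)C(C)C)c2OCOC | intermediate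
18 | lithium enolate of 17 (terminal) | [Li]OC(=C)CC[C@]1(C)[C@H](O[Si](CC)(CC)CC)CCC[C@H]1/C(C)=C/c2cc(CO[Si](C(C)C)(C(C)C)C(C)C)cc(O[Si](C(C)C)(C(C)C)C(C)C)c2OCOC | intermediate
19 | alkenyl triflate (C8(OTf)=C13H2) | C=C(OS(=O)(=O)C(F)(F)F)CC[C@]1(C)[C@H](O[Si](CC)(CC)CC)CCC[C@H]1/C(C)=C/c2cc(CO[Si](C(C)C)(C(C)C)C(C)C)cc(O[Si](C(C)C)(C(C)C)C(C)C)c2OCOC | intermediate
20 | trans-decalin, 8(13)-methylene, 9β-CH3, 9α-CH2Ar, 5β-CH3, 10α-H, 4α-OSiEt3 | CC[Si](CC)(CC)O[C@@H]1CCC[C@H]2[C@](C)(Cc3cc(CO[Si](C(C)C)(C(C)C)C(C)C)cc(O[Si](C(C)C)(C(C)C)C(C)C)c3OCOC)C(=C)CC[C@]12C | intermediate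
21 | trans-decalin, 8β-CH3, 9β-CH3, 9α-CH2Ar, 5β-CH3, 10α-H, 4α-OSiEt3 | CC[Si](CC)(CC)O[C@@H]1CCC[C@H]2[C@](C)(Cc3cc(CO[Si](C(C)C)(C(C)C)C(C)C)cc(O[Si](C(C)C)(C(C)C)C(C)C)c3OCOC)[C@@H](C)CC[C@]12C | intermediate
22 | 4α-hydroxy decalin | O[C@@H]1CCC[C@H]2[C@](C)(Cc3cc(CO[Si](C(C)C)(C(C)C)C(C)C)cc(O[Si](C(C)C)(C(C)C)C(C)C)c3OCOC)[C@@H](C)CC[C@]12C | intermediate
23 | decalin-4-one | O=C1CCC[C@H]2[C@](C)(Cc3cc(CO[Si](C(C)C)(C(C)C)C(C)C)cc(O[Si](C(C)C)(C(C)C)C(C)C)c3OCOC)[C@@H](C)CC[C@]12C | intermediate
24 | 4(11)-methylene decalin, arene fully protected | C=C1CCC[C@H]2[C@](C)(Cc3cc(CO[Si](C(C)C)(C(C)C)C(C)C)cc(O[Si](C(C)C)(C(C)C)C(C)C)c3OCOC)[C@@H](C)CC[C@]12C | intermediate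
25 | aryl trimethylsilyl ether at O6′ | C=C1CCC[C@H]2[C@](C)(Cc3cc(CO[Si](C(C)C)(C(C)C)C(C)C)cc(O[Si](C(C)C)(C(C)C)C(C)C)c3O[Si](C)(C)C)[C@@H](C)CC[C@]12C | intermediate
26 | C6′ phenol | C=C1CCC[C@H]2[C@](C)(Cc3cc(CO[Si](C(C)C)(C(C)C)C(C)C)cc(O[Si](C(C)C)(C(C)C)C(C)C)c3O)[C@@H](C)CC[C@]12C | intermediate
27 | pyridinium aryl sulfate, bis(triisopropylsilyl) ether | C=C1CCC[C@H]2[C@](C)(Cc3cc(CO[Si](C(C)C)(C(C)C)C(C)C)cc(O[Si](C(C)C)(C(C)C)C(C)C)c3OS(=O)(=O)[O-])[C@@H](C)CC[C@]12C.c1cc[nH+]cc1 | intermediate
28 | tetrabutylammonium salt of the target sulfate | C=C1CCC[C@H]2[C@](C)(Cc3cc(CO)cc(O)c3OS(=O)(=O)[O-])[C@@H](C)CC[C@]12C.CCCC[N+](CCCC)(CCCC)CCCC | intermediate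
29 | 2-hydroxy-4-(hydroxymethyl)-6-{[(5S,8S,9R,10S)-5,8,9-trimethyl-4-methylidenedecalin-9-yl]methyl}phenyl hydrogen sulfate | C=C1CCC[C@H]2[C@](C)(Cc3cc(CO)cc(O)c3OS(=O)(=O)O)[C@@H](C)CC[C@]12C | target

## Step count and risks

Total: 20 steps. Longest linear sequence: 19 steps (1 to 29 through steps 1–7 and 9–20); step 8 is a one-step side branch.

**Step 9 (key step).**
- Risk: turnover may be too slow. Dienal 10 is a trisubstituted, cross-conjugated dienophile whose LUMO is raised by the electron-rich styrene, so acid-induced desilylation or oligomerisation of the diene can outrun cycloaddition. The bulky β-substituent may also disturb the stacking under the catalyst and erode facial selectivity.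
- Fallback (absolute configuration by resolution instead of catalysis): 10 and 12 are combined under Me2AlCl in CH2Cl2 to give racemic 13. This is reduced with i-Bu2AlH to the primary neopentyl alcohol F1. F1 is esterified with (S)-O-methylmandelic acid (carbodiimide, 4-dimethylaminopyridine), and the diastereomeric esters are separated by chromatography. The (S)-O-methylmandelate ester F2 of the (4R,5S,10S) series is cleaved with i-Bu2AlH back to enantiopure F1, which is oxidised with DMP to 13, where the route resumes.

**Step 13.**
- Risk: formate may reduce the alkenylpalladium species before it inserts into the hindered styrene. After insertion, the benzylpalladium may close a three-membered ring onto the new exocyclic alkene and rearrange the skeleton. Insertion through the disfavoured rotamer would invert C9.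
- Fallback (radical instead of palladium-mediated closure): from ketone 17, NaBH4 gives the secondary alcohol F3 (C8 epimers, of no consequence). I2, PPh3 and imidazole give the secondary iodide F4. Slow addition of Bu3SnH with azobisisobutyronitrile in hot benzene generates the C8 radical, which closes 6-exo onto C9 through the same chair; the benzylic radical is reduced, and the product is 21 directly. Hydrogen transfer from C10 to the radical is the reason this closure is second choice.

**Step 11.**
- Risk: incomplete reduction of the two hindered disubstituted alkenes (both flank the quaternary C5), or creeping reduction of the styrene under forcing conditions.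
- Fallback (two chemoselective reductions in place of one): from 16, [(Ph3P)CuH]6 delivers hydride only to the enone and gives the ring A alkene ketone F5. Diimide, generated from 2-nitrobenzenesulfonohydrazide and Et3N, then reduces the cis-disubstituted ring alkene but not the trisubstituted styrene, returning to 17.

**Step 14.**
- Risk: the exocyclic alkene may migrate into ring B on the metal surface, leaving a hindered trisubstituted alkene that resists reduction, or the facial selectivity may be poor.
- Fallback (radical hydrogen-atom-transfer hydrogenation instead of surface catalysis): from 20, Mn(dpm)3 (dpm = 2,2,6,6-tetramethylheptane-3,5-dionate), PhSiH3 and t-BuOOH in i-PrOH reduce the alkene through the tertiary C8 radical. This takes up hydrogen to give the thermodynamically preferred equatorial C13 and returns to 21. The fallback makes no new compound (F0).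

**Step 18.**
- Risk: incomplete cleavage at the doubly flanked O6′, loss of a silyl ether, or acid-induced migration of the C4=C11 alkene into ring A if free triflic acid develops.
- Fallback (cleave the acetal before the alkene exists): from ketone 23, ZnBr2 and n-PrSH in CH2Cl2 at 0 °C remove the methoxymethyl group to give the phenol ketone F6. F6 is methylenated as its potassium phenoxide with excess ylide from Ph3PCH3Br and KOt-Bu, and re-enters the route at 26.

## Further compounds

F1 | step 9 | [(1R,2R,6S)-6-[(E)-1-Ar-prop-1-en-2-yl]-1-methyl-2-(triethylsilyloxy)cyclohex-3-en-1-yl]methanol | OC[C@]1(C)[C@H](O[Si](CC)(CC)CC)C=CC[C@H]1/C(C)=C/c2cc(CO[Si](C(C)C)(C(C)C)C(C)C)cc(O[Si](C(C)C)(C(C)C)C(C)C)c2OCOC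
F2 | step 9 | (S)-O-methylmandelate ester of F1 | CO[C@H](C(=O)OC[C@]1(C)[C@H](O[Si](CC)(CC)CC)C=CC[C@H]1/C(C)=C/c2cc(CO[Si](C(C)C)(C(C)C)C(C)C)cc(O[Si](C(C)C)(C(C)C)C(C)C)c2OCOC)c3ccccc3
F3 | step 13 | secondary alcohol from 17 (C8 epimers) | CC(O)CC[C@]1(C)[C@H](O[Si](CC)(CC)CC)CCC[C@H]1/C(C)=C/c2cc(CO[Si](C(C)C)(C(C)C)C(C)C)cc(O[Si](C(C)C)(C(C)C)C(C)C)c2OCOC
F4 | step 13 | secondary iodide (C8 epimers) | CC(I)CC[C@]1(C)[C@H](O[Si](CC)(CC)CC)CCC[C@H]1/C(C)=C/c2cc(CO[Si](C(C)C)(C(C)C)C(C)C)cc(O[Si](C(C)C)(C(C)C)C(C)C)c2OCOC
F5 | step 11 | ring A alkene ketone (enone reduced, C2=C3 retained) | CC(=O)CC[C@]1(C)[C@H](O[Si](CC)(CC)CC)C=CC[C@H]1/C(C)=C/c2cc(CO[Si](C(C)C)(C(C)C)C(C)C)cc(O[Si](C(C)C)(C(C)C)C(C)C)c2OCOC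
F0 | step 14 | none | none
F6 | step 18 | phenol ketone (O6′ free, decalin-4-one) | O=C1CCC[C@H]2[C@](C)(Cc3cc(CO[Si](C(C)C)(C(C)C)C(C)C)cc(O[Si](C(C)C)(C(C)C)C(C)C)c3O)[C@@H](C)CC[C@]12C
A1 | alternative 1 | rearranged 4(11)-ene with 5-bromo-2,3-dimethoxybenzyl group | C=C1CCC[C@H]2[C@](C)(Cc3cc(Br)cc(OC)c3OC)[C@@H](C)CC[C@]12C
A2 | alternative 1 | 9-(5-bromo-2,3-dimethoxybenzyl) drimane 8(12)-ene | C=C1CC[C@H]2C(C)(C)CCC[C@]2(C)[C@H]1Cc1cc(Br)cc(OC)c1OC
A3 | alternative 2 | trans-decalin 8-ketone with C9 8-phenylmenthyl ester and C4 methylene (the structure does not show the hand of the auxiliary) | C=C1CCC[C@H]2[C@](C(=O)OC3CC(C)CCC3C(C)(C)c3ccccc3)(Cc3cc(CO[Si](C)(C)C(C)(C)C)cc(O[Si](C(C)C)(C(C)C)C(C)C)c3OCC=C)C(=O)CC[C@]12C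
A4 | alternative 3 | 2-allyloxy-3-(decalinylmethyl)cyclohex-2-enone 5-carboxylate | C=C1CCC[C@H]2[C@](C)(CC3=C(OCC=C)C(=O)C[C@H](C(=O)OC)C3)[C@@H](C)CC[C@]12C
A5 | alternative 3 | 1-(decalin-9-yl)propan-2-one (methyl ketone on C15) | C=C1CCC[C@H]2[C@](C)(CC(C)=O)[C@@H](C)CC[C@]12C
A6 | alternative 3 | methyl (E)-5-(allyloxy)-4-oxopent-2-enoate | COC(=O)/C=C/C(=O)COCC=C
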